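The earlier runs and the new flask were computed on assumed constants, and the scatter is random.

**No constants.** You have no rate constants for this scheme, so start from a balance, which needs none. The flask charges 0.800 M of reagent against 0.40 M of substrate, so 2.00 per substrate: call this the reagent cover, reagent charged over substrate charged, with each substrate taking one reagent. The substrate is therefore the limiting reagent, and once its whole charge has reacted, 50.0% of the reagent remains, 0.400 M per starting volume.

| flask | substrate | reagent | remark | time |
|---|---|---|---|---|
| cedar | 0.40 M (fed, over 40 min) | 1.2 M | run made earlier; the fed solution adds 1.0 times the starting volume |  |
| flask | 0.40 M (fed, over 40 min) | 0.800 M | the fed solution adds 1.0 times the starting volume | 6.0 h |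

cedar run (percent of the substrate charged)

| time / min | substrate / % | target / % |
|---|---|---|
| 5.00 | 13 | 2 |
| 12.0 | 25 | 0 |
| 25.0 | 43 | 1 |
| 40.0 | 67 | 0 |

(each reading ± 2 percentage points)

- part of the substrate that has reacted at 6.0 h
- share of the unused reagent that is free and not bound as idle adduct, at 6.0 h

- released group is meant together with its idle adduct
- every charge counts on the volume at the start, and the solution that is fed holds the whole dose
- what may be going on: intermediate -> side product; reagent + released group <-> idle adduct; intermediate <-> target + released group; substrate -> decomposition product; substrate + reagent <-> intermediate
- percentages count the whole charge, also what has not yet gone in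
- the earlier runs do not show how much of reagent is bound; that part of a forecast is a guess

**How fast?** But a balance says nothing of time. In cedar, between 25.0 min and 40.0 min, the feed brought 37.5% of the charge while substrate rose 24 percentage points. That reads as a substrate half-life of 42.4 min near 0.600 M reagent.

**Falling reagent.** You should object that the flask has less reagent, and that it falls. The cover gives its floor, 0.200 M after dilution, which stretches the half-life to 127 min. Over the 320 min after the feed, that leaves 17.5% of what stood at its end, so, taking the whole charge as standing there, I reckon 82.5% reacted. One doubt stays: intermediate may run back, and I have not computed that.

**Free reagent.** Each idle adduct holds one released group, and each released group came with one target. Read target as 2%, the size of the scatter, take every released group as bound, and set that amount against the surplus: I reckon 98.0% free. But cedar ended at 40.0 min, and target may grow later.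

**The forecast.** It gives 88% (68% to 98%) reacted and 70% (30% to 97%) free, reasoning “Target forms slowly, so little released group exists, and most unused reagent is probably free.” My free share stands higher, my reacted part lower.

**What ran.** The flask gives 95.2% reacted and 99.3% free.

    intermediate → side product (k = 0.00731 s⁻¹)
    reagent + released group ⇌ idle adduct, settled at all times (K = 3.13 M⁻¹)
    intermediate ⇌ target + released group (K = 0.950 M, k = 1.41 × 10⁻⁴ s⁻¹)
    substrate → decomposition product (k = 8.94 × 10⁻⁷ s⁻¹)
    substrate + reagent ⇌ intermediate (K = 1.30 M⁻¹, k = 6.17 × 10⁻⁴ M⁻¹ s⁻¹)

Substrate and reagent made intermediate, 51% of that step's turnover up to 6.0 h done by 1.20 h, and intermediate went on to side product, 85% of that loss up to 6.0 h done by 3.00 h. At 6.00 h the flask holds 52.3% of its reagent, near the 50.0% its cover leaves. A neighbour flask with 1.6 M substrate has cover 0.500, enough for 50.0% of that substrate; there reagent falls to 0.48%, and 49% of the substrate stays.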